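All constants stand for no real mixture; what happens was integrated by code.

The ratio of the equilibrium constant for protonating the nucleophile to that for forming the salt of the base, 0.660, is the split ratio: c(protonated nucleophile)/c(nucleophile) equals it times c(salt of the base)/c(free base).

| setting | gamma | alpha |
|---|---|---|
| electrophile | 0.050 M | 0.050 M |
| nucleophile | 0.125 M | 0.125 M |
| free base | 0.100 M | 0.130 M |
| scavenger | 0.0400 M | 0.0400 M |
| time | 2.0 min | 2.0 min |

    electrophile + nucleophile → acid set free + target (k1 = 0.27 M⁻¹ s⁻¹)
    nucleophile + acid set free ⇌ protonated nucleophile, settled at all times (K2 = 9900 M⁻¹)
    acid set free + free base ⇌ salt of the base, settled at all times (K3 = 15000 M⁻¹)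
    nucleophile + acid set free ⇌ idle adduct, settled at all times (K4 = 28 M⁻¹)
    acid set free + scavenger → scavenged by-product (k5 = 36 M⁻¹ s⁻¹)
    2 nucleophile → homo dimer (k6 = 0.055 M⁻¹ s⁻¹)

- amounts and yields of acid set free count idle adduct too
- a step written with two of one species runs at k times the square of its concentration and takes two of it each time
- run time (gamma): 2.0 min

- part of the electrophile that has reacted at the end, gamma
- part of the electrophile that has reacted at the end, alpha
- what raising the concentration of free base from its lowest to its highest value here does to the part of the electrophile that has reacted (changes below 5 percentage points count as none) (no change / it rises / it falls)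

We turn the question round: what would the numbers need for more free base to move the reacted part by 5 percentage points? Treat the coupling of electrophile and nucleophile roughly, as if it were first-order in electrophile, with a remaining share y. A relative gain in coupling rate then moves the reacted part by that gain times −y ln y, a factor that peaks at 0.368. So on this rough picture alpha would need a rate gain over gamma of at least

13.6 %.

We take the mid-point of the coupling, with 0.0250 M of acid set free, all counted as salt of the base. The split ratio then gives c(protonated nucleophile)/c(nucleophile), and from it the free share, meaning free nucleophile over free plus protonated nucleophile:

gamma: 0.220, so a free share of 82.0 %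
alpha: 0.157, so a free share of 86.4 %

The gain is 5.43 %, less than the need, and on the same picture it moves the reacted part by about 2 points at the peak of that factor. Our reckoning therefore commits to no change, though it gives no conversion of its own.

The forecast gave 81 % for gamma and 82.5 % for alpha, hence no change, on the grounds of the share of nucleophile tied up as its protonated form, “leaving extra base with little to add”.

The simulation gives 82.5 % for gamma and 82.9 % for alpha, a change of 0.41 points, which counts as no change. At 2.00 min gamma holds 0.0296 M of salt of the base with 70 % of its free base left, and alpha holds 0.0322 M with 75 % left. The split ratio turns these into c(protonated nucleophile)/c(nucleophile) of 0.278 in gamma and 0.217 in alpha. In the flask like gamma but charged with 0.031 M of nucleophile, it gives 0.133 at 2.00 min, and 38.4 % of the electrophile has reacted.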